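**Plan**
- Retrosynthesis: the four phenols are carried as benzyl ethers and C3 carries an allyl ester; ring C is cut first at C3–C4, then at the O1–C2 ether (phenoxide plus glycidate), then the ring A formyl C–C bond, and last the C6 side chain back to a 1,1-diarylethene from an acetophenone and an aryl Grignard reagent.
- Forward: ring A acetophenone → diarylethene → hydrogenation → phenol → salicylaldehyde; O1–C2 ether by epoxide opening; oxidation to the keto ester; ring C is closed last by C3–C4 bond formation; the ester is then removed and the benzyl ethers cleaved.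
- Enabling feature: C4 (aryl ketone on ring A) and C3 (carbinol) form an α-ketol, the retron of a benzoin; C2 beside it is benzylic, bound to O1, and becomes acidic once C3 is a keto ester carbonyl, so its epimers interconvert while ring C closes.
- Stereochemistry: the side-chain methine comes from an iridium-catalysed asymmetric hydrogenation, C2 from the chiral triazolylidene under dynamic kinetic resolution, C3 from protonation after decarboxylation (hydroxyl trans to the C2 aryl group).

Key step: step 10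

Assumption: the antipode of each chiral catalyst (hydrogenation ligand, triazolium salt) that gives the drawn configuration is fixed by a preliminary screen; the C3 configuration drawn for 16 is the expected one and does not affect the outcome.

**Route**

Step 1
Reactants: 1 2,4,6-trihydroxyacetophenone
Product: 2 1-[2,6-dihydroxy-4-(methoxymethoxy)phenyl]ethanone
Conditions: MOMCl (1.0 equiv), iPr2NEt, THF, 0 °C
Reagents that add atoms: chloromethyl methyl ether, COCCl
Why: O-alkylation (MOM protection) should occur first at the 4-hydroxyl, which is the most acidic one and the only one not hydrogen-bonded to the acetyl group.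

Step 2
Reactants: 2 1-[2,6-dihydroxy-4-(methoxymethoxy)phenyl]ethanone
Product: 3 1-[2,6-bis(benzyloxy)-4-(methoxymethoxy)phenyl]ethanone
Conditions: BnBr (2.5 equiv), K2CO3, DMF, 70 °C
Reagents that add atoms: benzyl bromide, BrCc1ccccc1
Why: Williamson etherification under forcing carbonate/DMF conditions benzylates both chelated ortho hydroxyls, while the MOM acetal is stable to base.

Step 3
Reactants: 3 1-[2,6-bis(benzyloxy)-4-(methoxymethoxy)phenyl]ethanone; 4 1-(benzyloxy)-4-bromobenzene
Product: 7 1,3-bis(benzyloxy)-2-{1-[4-(benzyloxy)phenyl]ethenyl}-5-(methoxymethoxy)benzene, via [4-(benzyloxy)phenyl]magnesium bromide 5 (not isolated), via tertiary carbinol 6 (not isolated)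
Conditions: 4, Mg, THF, reflux; then 3, LaCl3·2LiCl, THF, 0 °C to rt; crude carbinol, PPTS (cat.), PhMe, 60 °C
Reagents that add atoms: none
Why: Grignard addition to the hindered, enolisable ketone (the lanthanum salt suppresses enolisation) followed by acid-catalysed E1 dehydration of the doubly benzylic tertiary carbinol should give the 1,1-diarylethene, the mild acid leaving the MOM ether intact.

Step 4
Reactants: 7 1,3-bis(benzyloxy)-2-{1-[4-(benzyloxy)phenyl]ethenyl}-5-(methoxymethoxy)benzene
Product: 8 1,3-bis(benzyloxy)-2-{(1R)-1-[4-(benzyloxy)phenyl]ethyl}-5-(methoxymethoxy)benzene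
Conditions: [Ir(cod)(L)][B(3,5-(CF3)2C6H3)4] (1 mol %, L = chiral phosphite-oxazoline P,N ligand), H2 (1 bar), CH2Cl2, rt
Reagents that add atoms: none
Why: Iridium-catalysed asymmetric hydrogenation of an unfunctionalised terminal 1,1-diarylethene should set the R methine, because the doubly ortho-substituted ring A is twisted out of the alkene plane while the para-substituted ring stays coplanar, which lets the catalyst distinguish the two aryl groups; the homogeneous catalyst does not cleave benzyl ethers.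

Step 5
Reactants: 8 1,3-bis(benzyloxy)-2-{(1R)-1-[4-(benzyloxy)phenyl]ethyl}-5-(methoxymethoxy)benzene
Product: 9 3,5-bis(benzyloxy)-4-{(1R)-1-[4-(benzyloxy)phenyl]ethyl}phenol
Conditions: HCl (conc., cat.), MeOH–THF, 45 °C
Reagents that add atoms: none
Why: Acid-catalysed acetal methanolysis removes only the MOM group; the benzyl ethers and the non-ionisable methine stereocentre should be inert.

Step 6
Reactants: 9 3,5-bis(benzyloxy)-4-{(1R)-1-[4-(benzyloxy)phenyl]ethyl}phenol
Product: 10 2,4-bis(benzyloxy)-3-{(1R)-1-[4-(benzyloxy)phenyl]ethyl}-6-hydroxybenzaldehyde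
Conditions: MgCl2, Et3N, (CH2O)n, MeCN, reflux
Reagents that add atoms: paraformaldehyde (as formaldehyde), C=O
Why: Magnesium-mediated ortho-formylation of a phenol (Casnati–Skattebøl reaction) delivers formaldehyde to an ortho carbon of the magnesium phenoxide and a second formaldehyde oxidises the benzylic alkoxide; the two ortho positions are equivalent and the para position is blocked, so a single aldehyde should result.

Step 7
Reactants: 11 4-(benzyloxy)benzaldehyde; 12 allyl chloroacetate
Product: 13 allyl trans-3-[4-(benzyloxy)phenyl]oxirane-2-carboxylate (racemic)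
Conditions: KOtBu, THF, −10 °C to rt
Reagents that add atoms: none
Why: Darzens glycidic ester condensation; the racemate suffices because both epoxide carbons lose their configuration later (the future C3 by oxidation, the future C2 by enolisation).

Step 8
Reactants: 10 2,4-bis(benzyloxy)-3-{(1R)-1-[4-(benzyloxy)phenyl]ethyl}-6-hydroxybenzaldehyde; 13 allyl trans-3-[4-(benzyloxy)phenyl]oxirane-2-carboxylate (racemic)
Product: 14 allyl 3-[3,5-bis(benzyloxy)-4-{(1R)-1-[4-(benzyloxy)phenyl]ethyl}-2-formylphenoxy]-3-[4-(benzyloxy)phenyl]-2-hydroxypropanoate (diastereomer mixture in the propanoate chain)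
Conditions: Cs2CO3 (0.2 equiv), DMF, 60 °C
Reagents that add atoms: none
Why: Base-catalysed epoxide opening by the phenoxide at the benzylic β-carbon of the glycidic ester (SN2, assisted by the para-alkoxyphenyl group) forms the O1–C2 ether; with the aldehyde already in place no formylation has to be run on this acid-labile benzylic ether, and the diastereomer ratio is irrelevant.

Step 9
Reactants: 14 allyl 3-[3,5-bis(benzyloxy)-4-{(1R)-1-[4-(benzyloxy)phenyl]ethyl}-2-formylphenoxy]-3-[4-(benzyloxy)phenyl]-2-hydroxypropanoate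
Product: 15 allyl 3-[3,5-bis(benzyloxy)-4-{(1R)-1-[4-(benzyloxy)phenyl]ethyl}-2-formylphenoxy]-3-[4-(benzyloxy)phenyl]-2-oxopropanoate (C3 epimers of the chain, interconverting)
Conditions: Dess–Martin periodinane, CH2Cl2, 0 °C to rt
Reagents that add atoms: none
Why: Dess–Martin oxidation converts the secondary α-hydroxy ester into the α-keto ester under neutral conditions that should leave the aldehyde, the allyl ester and the benzyl ethers untouched; the future C2 thereby becomes epimerisable.

Step 10
Reactants: 15 allyl 3-[3,5-bis(benzyloxy)-4-{(1R)-1-[4-(benzyloxy)phenyl]ethyl}-2-formylphenoxy]-3-[4-(benzyloxy)phenyl]-2-oxopropanoate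
Product: 16 allyl (2R,3R)-5,7-bis(benzyloxy)-2-[4-(benzyloxy)phenyl]-6-{(1R)-1-[4-(benzyloxy)phenyl]ethyl}-3-hydroxy-4-oxochromane-3-carboxylate (3-hydroxyl trans to the 2-aryl group)
Conditions: aminoindanol-derived N-pentafluorophenyl triazolium tetrafluoroborate (20 mol %, antipode chosen for 2R), K2CO3 (30 mol %), MTBE, rt
Reagents that add atoms: none
Why: Proposed new method: the triazolylidene adds to the only aldehyde (C4), the resulting Breslow intermediate attacks the adjacent, strongly electrophilic keto ester carbonyl (C3) in a 6-exo-trig closure that forms C3–C4 and ring C, and loss of the carbene releases the tertiary ketol. The closest known reactions are the carbene-catalysed intramolecular aldehyde–ketone crossed benzoin giving 3-hydroxychroman-4-ones and the dynamic kinetic cross-benzoin of β-stereogenic α-keto esters; combining them in one substrate is the untested part. C2 is set by the chiral catalyst through dynamic kinetic resolution, since the carbonate that frees the carbene also enolises the acidic C2–H (benzylic, α to the 1,2-dicarbonyl) and both epimers should drain through the faster, matched closure with the C2 aryl group equatorial. C3 follows from C2 by substrate control in the chair-like closure (ketone oxygen anti to O1, ester cis to the aryl group) and is erased in the next step in any case. Chemoselectivity rests on the substrate offering a single aldehyde as donor and a keto ester as acceptor; an aldehyde at C3 is avoided because its own Breslow intermediate would expel the ring A aryloxide. The remote methine on the C6 side chain is not acidic under carbonate and should stay untouched.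

Step 11
Reactants: 16 allyl (2R,3R)-5,7-bis(benzyloxy)-2-[4-(benzyloxy)phenyl]-6-{(1R)-1-[4-(benzyloxy)phenyl]ethyl}-3-hydroxy-4-oxochromane-3-carboxylate
Product: 19 (2R,3R)-5,7-bis(benzyloxy)-2-[4-(benzyloxy)phenyl]-6-{(1R)-1-[4-(benzyloxy)phenyl]ethyl}-3-hydroxychroman-4-one, via β-keto acid 17 (not isolated), via enediol 18 (not isolated)
Conditions: Pd(PPh3)4 (5 mol %), morpholine (3 equiv), THF, rt
Reagents that add atoms: none
Why: Tsuji–Trost deallylation with zerovalent palladium (morpholine traps the allyl group) gives β-keto acid 17, which loses CO2 through enediol 18; protonation at C3 rather than C4 is favoured because it leaves the carbonyl conjugated with the electron-rich ring A, and it should settle on the diequatorial 2,3-trans ketol, while C2 cannot ionise because the 4'-oxygen is still benzylated.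

Step 12
Reactants: 19 (2R,3R)-5,7-bis(benzyloxy)-2-[4-(benzyloxy)phenyl]-6-{(1R)-1-[4-(benzyloxy)phenyl]ethyl}-3-hydroxychroman-4-one
Product: 20 (2R,3R)-3,5,7-trihydroxy-2-(4-hydroxyphenyl)-6-[(1R)-1-(4-hydroxyphenyl)ethyl]chroman-4-one
Conditions: H2 (1 atm), Pd/C, EtOAc–MeOH, rt
Reagents that add atoms: none
Why: Catalytic hydrogenolysis cleaves the four benzyl ethers under neutral conditions; the vinylogous-ester-like C4 ketone, the cyclic O1–C2 ether and the three stereocentres are expected to survive at 1 atm and room temperature.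

**Compound list**
1 | 2,4,6-trihydroxyacetophenone | CC(=O)c1c(O)cc(O)cc1O | starting material
2 | 1-[2,6-dihydroxy-4-(methoxymethoxy)phenyl]ethanone | CC(=O)c1c(O)cc(OCOC)cc1O | intermediate
3 | 1-[2,6-bis(benzyloxy)-4-(methoxymethoxy)phenyl]ethanone | CC(=O)c1c(OCc2ccccc2)cc(OCOC)cc1OCc1ccccc1 | intermediate
4 | 1-(benzyloxy)-4-bromobenzene | Brc1ccc(OCc2ccccc2)cc1 | starting material
5 | [4-(benzyloxy)phenyl]magnesium bromide | Br[Mg]c1ccc(OCc2ccccc2)cc1 | intermediate
6 | 1-[2,6-bis(benzyloxy)-4-(methoxymethoxy)phenyl]-1-[4-(benzyloxy)phenyl]ethanol (racemic tertiary carbinol) | CC(O)(c1ccc(OCc2ccccc2)cc1)c1c(OCc2ccccc2)cc(OCOC)cc1OCc1ccccc1 | intermediate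
7 | 1,3-bis(benzyloxy)-2-{1-[4-(benzyloxy)phenyl]ethenyl}-5-(methoxymethoxy)benzene | C=C(c1ccc(OCc2ccccc2)cc1)c1c(OCc2ccccc2)cc(OCOC)cc1OCc1ccccc1 | intermediate
8 | 1,3-bis(benzyloxy)-2-{(1R)-1-[4-(benzyloxy)phenyl]ethyl}-5-(methoxymethoxy)benzene | C[C@H](c1ccc(OCc2ccccc2)cc1)c1c(OCc2ccccc2)cc(OCOC)cc1OCc1ccccc1 | intermediate
9 | 3,5-bis(benzyloxy)-4-{(1R)-1-[4-(benzyloxy)phenyl]ethyl}phenol | C[C@H](c1ccc(OCc2ccccc2)cc1)c1c(OCc2ccccc2)cc(O)cc1OCc1ccccc1 | intermediate
10 | 2,4-bis(benzyloxy)-3-{(1R)-1-[4-(benzyloxy)phenyl]ethyl}-6-hydroxybenzaldehyde | C[C@H](c1ccc(OCc2ccccc2)cc1)c1c(OCc2ccccc2)cc(O)c(C=O)c1OCc1ccccc1 | intermediate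
11 | 4-(benzyloxy)benzaldehyde | O=Cc1ccc(OCc2ccccc2)cc1 | starting material
12 | allyl chloroacetate | C=CCOC(=O)CCl | starting material
13 | allyl trans-3-[4-(benzyloxy)phenyl]oxirane-2-carboxylate (racemate; one enantiomer drawn) | C=CCOC(=O)[C@H]1O[C@@H]1c1ccc(OCc2ccccc2)cc1 | intermediate
14 | allyl 3-[3,5-bis(benzyloxy)-4-{(1R)-1-[4-(benzyloxy)phenyl]ethyl}-2-formylphenoxy]-3-[4-(benzyloxy)phenyl]-2-hydroxypropanoate (chain stereocentres undefined) | C[C@H](c1ccc(OCc2ccccc2)cc1)c1c(OCc2ccccc2)cc(OC(c2ccc(OCc3ccccc3)cc2)C(O)C(=O)OCC=C)c(C=O)c1OCc1ccccc1 | intermediate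
15 | allyl 3-[3,5-bis(benzyloxy)-4-{(1R)-1-[4-(benzyloxy)phenyl]ethyl}-2-formylphenoxy]-3-[4-(benzyloxy)phenyl]-2-oxopropanoate (chain C3 epimers, interconverting) | C[C@H](c1ccc(OCc2ccccc2)cc1)c1c(OCc2ccccc2)cc(OC(c2ccc(OCc3ccccc3)cc2)C(=O)C(=O)OCC=C)c(C=O)c1OCc1ccccc1 | intermediate
16 | allyl (2R,3R)-5,7-bis(benzyloxy)-2-[4-(benzyloxy)phenyl]-6-{(1R)-1-[4-(benzyloxy)phenyl]ethyl}-3-hydroxy-4-oxochromane-3-carboxylate | C[C@H](c1ccc(OCc2ccccc2)cc1)c1c(OCc2ccccc2)cc2c(c1OCc1ccccc1)C(=O)[C@@](O)(C(=O)OCC=C)[C@@H](c1ccc(OCc3ccccc3)cc1)O2 | intermediate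
17 | (2R,3R)-5,7-bis(benzyloxy)-2-[4-(benzyloxy)phenyl]-6-{(1R)-1-[4-(benzyloxy)phenyl]ethyl}-3-hydroxy-4-oxochromane-3-carboxylic acid | C[C@H](c1ccc(OCc2ccccc2)cc1)c1c(OCc2ccccc2)cc2c(c1OCc1ccccc1)C(=O)[C@@](O)(C(=O)O)[C@@H](c1ccc(OCc3ccccc3)cc1)O2 | intermediate
18 | (2R)-5,7-bis(benzyloxy)-2-[4-(benzyloxy)phenyl]-6-{(1R)-1-[4-(benzyloxy)phenyl]ethyl}-2H-chromene-3,4-diol (enediol) | C[C@H](c1ccc(OCc2ccccc2)cc1)c1c(OCc2ccccc2)cc2c(c1OCc1ccccc1)C(O)=C(O)[C@@H](c1ccc(OCc3ccccc3)cc1)O2 | intermediate
19 | (2R,3R)-5,7-bis(benzyloxy)-2-[4-(benzyloxy)phenyl]-6-{(1R)-1-[4-(benzyloxy)phenyl]ethyl}-3-hydroxychroman-4-one | C[C@H](c1ccc(OCc2ccccc2)cc1)c1c(OCc2ccccc2)cc2c(c1OCc1ccccc1)C(=O)[C@H](O)[C@@H](c1ccc(OCc3ccccc3)cc1)O2 | intermediate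
20 | (2R,3R)-3,5,7-trihydroxy-2-(4-hydroxyphenyl)-6-[(1R)-1-(4-hydroxyphenyl)ethyl]chroman-4-one | C[C@H](c1ccc(O)cc1)c1c(O)cc2c(c1O)C(=O)[C@H](O)[C@@H](c1ccc(O)cc1)O2 | target

**Count and risks**
Total steps: 12. Longest linear sequence: 11 (steps 1–6 and 8–12; step 7 is a one-step side branch).

Steps most likely to fail:

1. Step 10. The carbene may add too slowly to the doubly ortho-substituted, electron-rich aldehyde, so that the C2 enol attacks the aldehyde instead in a five-ring aldol closure; C2 selection may also be incomplete if epimerisation lags behind ring closure. The fallback gives up the benzoin disconnection for the classical chalcone epoxide route to trans-dihydroflavonols. It sets out from 10: protection with MOMCl/iPr2NEt gives 2,4-bis(benzyloxy)-3-{(1R)-1-[4-(benzyloxy)phenyl]ethyl}-6-(methoxymethoxy)benzaldehyde F1; MeMgBr addition gives the secondary carbinol F2; Dess–Martin oxidation gives the acetophenone F3; Claisen–Schmidt condensation with 11 (KOH, EtOH) gives the E-chalcone F4; Juliá–Colonna epoxidation (poly-L-leucine, urea–H2O2, DBU, THF) gives the (αR,βS)-epoxy ketone F5. HCl in MeOH then removes the MOM group, and the freed phenol opens the epoxide at the benzylic carbon with inversion in a 6-endo closure. The fallback comes back to the route at 19.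

2. Step 4. Enantiofacial discrimination may be poor, or turnover slow, at the hindered 1,1-diarylethene. The fallback changes substrate and mode of stereocontrol to a hydroxyl-directed rhodium hydrogenation of a 2-(1-arylvinyl)phenol. It sets out from 2: monobenzylation (BnBr 1 equiv, K2CO3, acetone; the second hydroxyl stays chelated) gives 1-[2-(benzyloxy)-6-hydroxy-4-(methoxymethoxy)phenyl]ethanone F6; excess Grignard reagent 5 (from 4) followed by PPTS gives 3-(benzyloxy)-2-{1-[4-(benzyloxy)phenyl]ethenyl}-5-(methoxymethoxy)phenol F7; [Rh(nbd)2]BF4 with a chiral ferrocenyl bisphosphine and H2 in MeOH gives, through phenol coordination to rhodium, 3-(benzyloxy)-2-{(1R)-1-[4-(benzyloxy)phenyl]ethyl}-5-(methoxymethoxy)phenol F8. Benzylation (BnBr, K2CO3, DMF) brings the fallback back at 8.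

3. Step 11. The enediol may be protonated kinetically on the face remote from the C2 aryl group, giving the 2,3-cis ketol; base equilibration at C3 would risk β-elimination of the ring A phenoxide and opening of ring C. The fallback replaces protonation control by a stereospecific displacement. It sets out from 16: the same deallylation–decarboxylation is run and the cis ketol, (2R,3S)-5,7-bis(benzyloxy)-2-[4-(benzyloxy)phenyl]-6-{(1R)-1-[4-(benzyloxy)phenyl]ethyl}-3-hydroxychroman-4-one F9, is taken on. Mitsunobu inversion with chloroacetic acid (PPh3, DIAD, THF), an SN2 reaction at the carbonyl-activated C3 with the nucleophile arriving anti to the aryl group, gives the trans chloroacetate F10. Thiourea with NaHCO3 in EtOH removes the chloroacetyl group under nearly neutral conditions, and the fallback comes back at 19.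

**Further compounds**
F1 | step 10 | 2,4-bis(benzyloxy)-3-{(1R)-1-[4-(benzyloxy)phenyl]ethyl}-6-(methoxymethoxy)benzaldehyde | C[C@H](c1ccc(OCc2ccccc2)cc1)c1c(OCc2ccccc2)cc(OCOC)c(C=O)c1OCc1ccccc1
F2 | step 10 | 1-[2,4-bis(benzyloxy)-3-{(1R)-1-[4-(benzyloxy)phenyl]ethyl}-6-(methoxymethoxy)phenyl]ethanol (carbinol epimers) | C[C@H](c1ccc(OCc2ccccc2)cc1)c1c(OCc2ccccc2)cc(OCOC)c(C(C)O)c1OCc1ccccc1
F3 | step 10 | 1-[2,4-bis(benzyloxy)-3-{(1R)-1-[4-(benzyloxy)phenyl]ethyl}-6-(methoxymethoxy)phenyl]ethanone | C[C@H](c1ccc(OCc2ccccc2)cc1)c1c(OCc2ccccc2)cc(OCOC)c(C(C)=O)c1OCc1ccccc1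
F4 | step 10 | (E)-1-[2,4-bis(benzyloxy)-3-{(1R)-1-[4-(benzyloxy)phenyl]ethyl}-6-(methoxymethoxy)phenyl]-3-[4-(benzyloxy)phenyl]prop-2-en-1-one | C[C@H](c1ccc(OCc2ccccc2)cc1)c1c(OCc2ccccc2)cc(OCOC)c(C(=O)/C=C/c2ccc(OCc3ccccc3)cc2)c1OCc1ccccc1
F5 | step 10 | [2,4-bis(benzyloxy)-3-{(1R)-1-[4-(benzyloxy)phenyl]ethyl}-6-(methoxymethoxy)phenyl]{(2R,3S)-3-[4-(benzyloxy)phenyl]oxiran-2-yl}methanone | C[C@H](c1ccc(OCc2ccccc2)cc1)c1c(OCc2ccccc2)cc(OCOC)c(C(=O)[C@@H]2O[C@H]2c2ccc(OCc3ccccc3)cc2)c1OCc1ccccc1
F6 | step 4 | 1-[2-(benzyloxy)-6-hydroxy-4-(methoxymethoxy)phenyl]ethanone | CC(=O)c1c(O)cc(OCOC)cc1OCc1ccccc1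
F7 | step 4 | 3-(benzyloxy)-2-{1-[4-(benzyloxy)phenyl]ethenyl}-5-(methoxymethoxy)phenol | C=C(c1ccc(OCc2ccccc2)cc1)c1c(O)cc(OCOC)cc1OCc1ccccc1
F8 | step 4 | 3-(benzyloxy)-2-{(1R)-1-[4-(benzyloxy)phenyl]ethyl}-5-(methoxymethoxy)phenol | C[C@H](c1ccc(OCc2ccccc2)cc1)c1c(O)cc(OCOC)cc1OCc1ccccc1
F9 | step 11 | (2R,3S)-5,7-bis(benzyloxy)-2-[4-(benzyloxy)phenyl]-6-{(1R)-1-[4-(benzyloxy)phenyl]ethyl}-3-hydroxychroman-4-one | C[C@H](c1ccc(OCc2ccccc2)cc1)c1c(OCc2ccccc2)cc2c(c1OCc1ccccc1)C(=O)[C@@H](O)[C@@H](c1ccc(OCc3ccccc3)cc1)O2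
F10 | step 11 | (2R,3R)-5,7-bis(benzyloxy)-2-[4-(benzyloxy)phenyl]-6-{(1R)-1-[4-(benzyloxy)phenyl]ethyl}-4-oxochroman-3-yl chloroacetate | C[C@H](c1ccc(OCc2ccccc2)cc1)c1c(OCc2ccccc2)cc2c(c1OCc1ccccc1)C(=O)[C@H](OC(=O)CCl)[C@@H](c1ccc(OCc3ccccc3)cc1)O2
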